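Lignan numbering is used: C7/C7' carry the aryl groups, C8/C8' are the bridgeheads (C8 bears OH), C9/C9' are the OCH2 carbons. Everything rests on the C7–C8 bond, which joins two vicinal oxygenated, acceptor-type carbons in the hydroxylated ring B (C8, C7, O, C9', C8') and is therefore made by radical–radical coupling. A Norrish–Yang photocyclisation of a ring A ketone, a trans-4-[(arylmethoxy)methyl]-5-aryltetrahydrofuran-3-one (C8 ketone), abstracts the benzylic C7–H and closes ring B, creating the C7–C8 bond, the tertiary hydroxyl and two stereocentres in one operation. The ketone is assembled from silylated vanillin by asymmetric propargylation, gold-catalysed oxidative cyclisation, hydroxymethylation and benzylation.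

Key step: step 8

Remark: ring A is C7'–O–C9–C8–C8' and ring B is C8–C7–O–C9'–C8'. The target is the (7S,8R,7'R,8'S) isomer, (1R,3aR,4S,6aS) in furofuran numbering, with both aryl groups on the convex face, cis to 8-OH and H-8'.

Assumption: the silylated vanillin building blocks 2 and 3 are made rather than bought. In the names below, Ar = 4-(tert-butyldimethylsilyloxy)-3-methoxyphenyl.

Step 1
Reactants: 1 vanillin (4-hydroxy-3-methoxybenzaldehyde)
Product: 2 4-(tert-butyldimethylsilyloxy)-3-methoxybenzaldehyde
Conditions: TBSCl, imidazole, DMF, 0 °C to rt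
Reagents that add atoms: tert-butyldimethylsilyl chloride (TBSCl), CC(C)(C)[Si](C)(C)Cl
Why: Imidazole-assisted silylation of the phenol masks the acidic O–H, which would otherwise consume the amide base of step 6 and quench the excited ketone of step 8.

Step 2
Reactants: 2 4-(tert-butyldimethylsilyloxy)-3-methoxybenzaldehyde
Product: 3 [4-(tert-butyldimethylsilyloxy)-3-methoxyphenyl]methanol
Conditions: NaBH4, THF/MeOH, 0 °C
Reagents that add atoms: none
Why: Borohydride reduction of the aldehyde should be fast at 0 °C, and the aryl silyl ether should survive the brief exposure.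

Step 3
Reactants: 3 [4-(tert-butyldimethylsilyloxy)-3-methoxyphenyl]methanol
Product: 4 4-(tert-butyldimethylsilyloxy)-3-methoxybenzyl 2,2,2-trichloroacetimidate
Conditions: Cl3CCN, DBU (10 mol%), CH2Cl2, 0 °C
Reagents that add atoms: trichloroacetonitrile, N#CC(Cl)(Cl)Cl
Why: Base-catalysed addition of the alcohol to the nitrile should give the trichloroacetimidate, a benzyl donor that is activated by mild acid in the same way as 4-methoxybenzyl trichloroacetimidate.

Step 4
Reactants: 2 4-(tert-butyldimethylsilyloxy)-3-methoxybenzaldehyde; 5 allenylboronic acid pinacol ester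
Product: 6 (R)-1-Ar-but-3-yn-1-ol
Conditions: (R)-TRIP (10 mol%), 4 Å molecular sieves, toluene, 0 °C
Reagents that add atoms: none
Why: Chiral phosphoric acid-catalysed propargylation (SE2' allenylboration through a closed six-membered transition state) should set C7' by catalyst control through Re-face attack; (R)-TRIP is expected to give the (R)-alcohol by analogy with simple aryl aldehydes, and the configuration is to be confirmed before going on (otherwise (S)-TRIP is used).

Step 5
Reactants: 6 (R)-1-Ar-but-3-yn-1-ol
Product: 7 (R)-5-Ar-dihydrofuran-3(2H)-one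
Conditions: Ph3PAuNTf2 (5 mol%), 8-methylquinoline N-oxide (1.5 equiv), 1,2-dichloroethane, rt, no acid additive
Reagents that add atoms: 8-methylquinoline N-oxide, Cc1cccc2ccc[n+]([O-])c12
Why: In this gold-catalysed alkyne oxidation the N-oxide adds to the internal carbon of the gold-bound terminal alkyne, N–O cleavage gives an α-oxo gold carbenoid at the terminal carbon, and O–H insertion of the hydroxyl closes ring A as the tetrahydrofuran-3-one without touching C7'.

Step 6
Reactants: 7 (R)-5-Ar-dihydrofuran-3(2H)-one; 8 formaldehyde (monomer gas from cracked paraformaldehyde)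
Product: 10 (4S,5R)-5-Ar-4-(hydroxymethyl)dihydrofuran-3(2H)-one, via lithium enolate 9 (not isolated)
Conditions: LDA (1.05 equiv), THF, −78 °C; then CH2O (gas), −78 °C; AcOH quench at −78 °C
Reagents that add atoms: none
Why: Kinetic deprotonation of a 3-oxotetrahydrofuran by a lithium amide should occur at C4 (C8'), away from the ring oxygen, and the aldol addition to formaldehyde should occur anti to the C5 aryl group, so C8' is set trans by substrate control (also the thermodynamic arrangement).

Step 7
Reactants: 10 (4S,5R)-5-Ar-4-(hydroxymethyl)dihydrofuran-3(2H)-one; 4 4-(tert-butyldimethylsilyloxy)-3-methoxybenzyl 2,2,2-trichloroacetimidate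
Product: 11 (4S,5R)-5-Ar-4-[(Ar-methoxy)methyl]dihydrofuran-3(2H)-one
Conditions: pyridinium p-toluenesulfonate (10 mol%), CH2Cl2, 0 °C to rt
Reagents that add atoms: none
Why: Acid-catalysed O-benzylation with a trichloroacetimidate (transfer of the electron-rich benzyl cation) should etherify the primary alcohol without base, so retro-aldol cleavage and epimerisation of the β-hydroxy ketone are avoided.

Step 8
Reactants: 11 (4S,5R)-5-Ar-4-[(Ar-methoxy)methyl]dihydrofuran-3(2H)-one
Product: 13 (1R,3aR,4S,6aS)-1,4-bis-Ar-tetrahydro-1H,3H-furo[3,4-c]furan-3a(4H)-ol (bis-TBS ether of the target), via 1,5-biradical 12 (not isolated)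
Conditions: hν (medium-pressure Hg lamp, Pyrex filter, λ > 300 nm), degassed benzene (0.01 M), rt
Reagents that add atoms: none
Why: n→π* excitation of the C8 ketone should be followed by 1,6-hydrogen transfer from the benzylic, α-oxygenated C7–H bond (seven-membered transition state; the γ position of this chain is the ether oxygen, so C7–H is the only activated C–H within reach) to give 1,5-biradical 12, whose ketyl (C8) and benzyl (C7) radical centres combine to form the C7–C8 bond. This is a Norrish–Yang photocyclisation through δ-hydrogen abstraction, the established way from β-alkoxy ketones to tetrahydrofuran-3-ols. Ring B (C8–C7–O–C9'–C8') closes by intramolecular radical–radical combination of the 1,5-biradical, which has no β-scission path and can therefore only cyclise or revert to 11. C8 is controlled by the C8' stereocentre: the three-atom tether reaches only the face of the ketyl carbon on which C9' stands, so the ring fusion must be cis and the hydroxyl comes out cis to H-8'. C7 is set in the recombination, where the aryl group should take the convex (exo) face, away from the C9 methylene of ring A and cis to the new hydroxyl. The step needs δ-hydrogen abstraction to outrun α-cleavage of the α-alkoxy ketone, which the doubly activated C7–H bond, the silyl-masked phenols (no phenolic O–H to quench the excited ketone) and dilute, oxygen-free conditions are meant to secure.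

Step 9
Reactants: 13 bis-TBS ether of the target
Product: 14 (1R,3aR,4S,6aS)-1,4-bis(4-hydroxy-3-methoxyphenyl)tetrahydro-1H,3H-furo[3,4-c]furan-3a(4H)-ol (target)
Conditions: TBAF (2.2 equiv), AcOH (2.2 equiv), THF, 0 °C
Reagents that add atoms: none
Why: Fluoride should cleave both aryl silyl ethers, and the acetic acid buffer keeps the phenoxides from opening the benzylic ethers through quinone methides, so no stereocentre is touched.

Compound list
1 | vanillin (4-hydroxy-3-methoxybenzaldehyde) | COc1cc(C=O)ccc1O | starting material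
2 | 4-(tert-butyldimethylsilyloxy)-3-methoxybenzaldehyde | COc1cc(C=O)ccc1O[Si](C)(C)C(C)(C)C | intermediate
3 | [4-(tert-butyldimethylsilyloxy)-3-methoxyphenyl]methanol | COc1cc(CO)ccc1O[Si](C)(C)C(C)(C)C | intermediate
4 | 4-(tert-butyldimethylsilyloxy)-3-methoxybenzyl 2,2,2-trichloroacetimidate | COc1cc(COC(=N)C(Cl)(Cl)Cl)ccc1O[Si](C)(C)C(C)(C)C | intermediate
5 | allenylboronic acid pinacol ester (4,4,5,5-tetramethyl-2-(propa-1,2-dien-1-yl)-1,3,2-dioxaborolane) | C=C=CB1OC(C)(C)C(C)(C)O1 | starting material
6 | (R)-1-[4-(tert-butyldimethylsilyloxy)-3-methoxyphenyl]but-3-yn-1-ol | COc1cc([C@@H](CC#C)O)ccc1O[Si](C)(C)C(C)(C)C | intermediate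
7 | (R)-5-[4-(tert-butyldimethylsilyloxy)-3-methoxyphenyl]dihydrofuran-3(2H)-one | COc1cc([C@@H]2OCC(=O)C2)ccc1O[Si](C)(C)C(C)(C)C | intermediate
8 | formaldehyde | C=O | starting material
9 | lithium C3–C4 enolate of 7 | COc1cc([C@@H]2OCC(O[Li])=C2)ccc1O[Si](C)(C)C(C)(C)C | intermediate
10 | (4S,5R)-5-[4-(tert-butyldimethylsilyloxy)-3-methoxyphenyl]-4-(hydroxymethyl)dihydrofuran-3(2H)-one | COc1cc([C@@H]2OCC(=O)[C@H]2CO)ccc1O[Si](C)(C)C(C)(C)C | intermediate
11 | (4S,5R)-5-[4-(tert-butyldimethylsilyloxy)-3-methoxyphenyl]-4-({[4-(tert-butyldimethylsilyloxy)-3-methoxyphenyl]methoxy}methyl)dihydrofuran-3(2H)-one | COc1cc([C@@H]2OCC(=O)[C@H]2COCc3ccc(O[Si](C)(C)C(C)(C)C)c(OC)c3)ccc1O[Si](C)(C)C(C)(C)C | intermediate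
12 | 1,5-biradical of 11 (ketyl radical at C8, benzyl radical at C7) | COc1cc([C@@H]2OC[C](O)[C@H]2CO[CH]c3ccc(O[Si](C)(C)C(C)(C)C)c(OC)c3)ccc1O[Si](C)(C)C(C)(C)C | intermediate
13 | (1R,3aR,4S,6aS)-1,4-bis[4-(tert-butyldimethylsilyloxy)-3-methoxyphenyl]tetrahydro-1H,3H-furo[3,4-c]furan-3a(4H)-ol | COc1cc([C@@H]2OC[C@@]3(O)[C@H](c4ccc(O[Si](C)(C)C(C)(C)C)c(OC)c4)OC[C@@H]23)ccc1O[Si](C)(C)C(C)(C)C | intermediate
14 | (1R,3aR,4S,6aS)-1,4-bis(4-hydroxy-3-methoxyphenyl)tetrahydro-1H,3H-furo[3,4-c]furan-3a(4H)-ol | COc1cc([C@@H]2OC[C@@]3(O)[C@H](c4ccc(O)c(OC)c4)OC[C@@H]23)ccc1O | target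

Total step count: 9. Longest linear sequence: 7 steps (steps 1, 4, 5, 6, 7, 8, 9).

Steps most likely to fail

Step 8. The excited α-alkoxy ketone may undergo α-cleavage faster than δ-hydrogen abstraction, the biradical may revert by back hydrogen transfer, or the radical recombination may show poor facial selectivity at C7. The fallback closes ring B by C7–O bond formation instead; it sets out from 10 and comes back at 14. The primary alcohol of 10 would be silylated (TBSCl, imidazole, CH2Cl2) to the primary TBS ether of 10 F1. Alcohol 3 would be converted with Ph3P·HBr (MeCN, reflux) into [4-(tert-butyldimethylsilyloxy)-3-methoxybenzyl]triphenylphosphonium bromide F2, whose ylide (KN(SiMe3)2, THF) would olefinate the C8 ketone of F1 to the C7=C8 benzylidene tetrahydrofuran F3 (either alkene geometry serves). OsO4/NMO would dihydroxylate F3 from the face anti to the C8' substituent to the C7,C8-diol F4, in which the C8 hydroxyl is already cis to H-8'. TBAF would remove the three silyl groups to give the pentaol F5. Catalytic camphorsulfonic acid (THF, rt) would then ionise the 4-hydroxybenzylic C7–OH, and the C9' hydroxyl would close ring B under thermodynamic control (aryl exo), which arrives at 14.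

Step 6. Enolisation may not be regioselective (C2 against C4), the C4 enolate may expel the ring oxygen by β-elimination and so erode the C5 configuration, and the aldol may run on to double addition or dehydration. The fallback installs C9' before ring A exists; it sets out from 2 and comes back at 11. Aldehyde 2 would be coupled with 4,7-dihydro-1,3-dioxepin-2-one (the cyclic carbonate of cis-but-2-ene-1,4-diol) in an iridium-catalysed anti-selective (hydroxymethyl)allylation ([Ir(cod)Cl]2, the SEGPHOS enantiomer that gives the (1R,2S) product, 4-chloro-3-nitrobenzoic acid, Cs2CO3, 2-propanol, THF) to give the anti diol (1R,2S)-1-Ar-2-vinylpropane-1,3-diol F6. The primary hydroxyl would be benzylated with imidate 4 (pyridinium p-toluenesulfonate) to the primary mono-ether F7. m-CPBA would give the terminal epoxide F8, and camphorsulfonic acid would bring about 5-endo opening at the terminal epoxide carbon by the benzylic hydroxyl to give the ring A tetrahydrofuran-3-ol F9. Dess–Martin periodinane would oxidise F9 to 11.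

Step 7. The acid may cause dehydration or retro-aldol cleavage of the β-hydroxy ketone or ionisation of the benzylic ring ether, and the electron-rich imidate may be consumed by self-alkylation. The fallback reverses the polarity of the C9'–O bond formation; it sets out from 10 and comes back at 11. Alcohol 10 would be mesylated (MsCl, Et3N, CH2Cl2, −20 °C) to the mesylate of 10 F10, which should eliminate under the same conditions to the 4-methylene ketone F11. Alcohol 3 would then add to F11 in a phosphine-catalysed oxa-Michael reaction (PMe3, THF), and protonation of the enolate would give the trans ketone 11.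

Further compounds
F1 | step 8 | (4S,5R)-5-Ar-4-[(tert-butyldimethylsilyloxy)methyl]dihydrofuran-3(2H)-one (primary TBS ether of 10) | COc1cc([C@@H]2OCC(=O)[C@H]2CO[Si](C)(C)C(C)(C)C)ccc1O[Si](C)(C)C(C)(C)C
F2 | step 8 | [4-(tert-butyldimethylsilyloxy)-3-methoxybenzyl]triphenylphosphonium bromide | COc1cc(C[P+](c2ccccc2)(c2ccccc2)c2ccccc2)ccc1O[Si](C)(C)C(C)(C)C.[Br-]
F3 | step 8 | C7=C8 benzylidene tetrahydrofuran from F1 (alkene geometry open, C7' and C8' as in 10) | COc1cc([C@@H]2OCC(=Cc3ccc(O[Si](C)(C)C(C)(C)C)c(OC)c3)[C@H]2CO[Si](C)(C)C(C)(C)C)ccc1O[Si](C)(C)C(C)(C)C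
F4 | step 8 | C7,C8-diol from F3 (C8 hydroxyl cis to H-8', C7 configuration open) | COc1cc([C@@H]2OC[C@@](O)(C(O)c3ccc(O[Si](C)(C)C(C)(C)C)c(OC)c3)[C@H]2CO[Si](C)(C)C(C)(C)C)ccc1O[Si](C)(C)C(C)(C)C
F5 | step 8 | fully desilylated pentaol from F4 | COc1cc([C@@H]2OC[C@@](O)(C(O)c3ccc(O)c(OC)c3)[C@H]2CO)ccc1O
F6 | step 6 | (1R,2S)-1-[4-(tert-butyldimethylsilyloxy)-3-methoxyphenyl]-2-vinylpropane-1,3-diol | COc1cc([C@H](O)[C@H](CO)C=C)ccc1O[Si](C)(C)C(C)(C)C
F7 | step 6 | primary Ar-methyl mono-ether of F6 | COc1cc([C@H](O)[C@H](COCc2ccc(O[Si](C)(C)C(C)(C)C)c(OC)c2)C=C)ccc1O[Si](C)(C)C(C)(C)C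
F8 | step 6 | terminal epoxide of F7 (epoxide configuration open) | COc1cc([C@H](O)[C@H](COCc2ccc(O[Si](C)(C)C(C)(C)C)c(OC)c2)C2CO2)ccc1O[Si](C)(C)C(C)(C)C
F9 | step 6 | ring A tetrahydrofuran-3-ol, the C8 alcohol corresponding to 11 (C8 configuration open) | COc1cc([C@@H]2OCC(O)[C@H]2COCc3ccc(O[Si](C)(C)C(C)(C)C)c(OC)c3)ccc1O[Si](C)(C)C(C)(C)C
F10 | step 7 | methanesulfonate of 10 | COc1cc([C@@H]2OCC(=O)[C@H]2COS(C)(=O)=O)ccc1O[Si](C)(C)C(C)(C)C
F11 | step 7 | 5-Ar-4-methylenedihydrofuran-3(2H)-one (C5 configuration as in 10) | COc1cc([C@@H]2OCC(=O)C2=C)ccc1O[Si](C)(C)C(C)(C)C
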